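## Retrosynthetic overview

1. Target 10 ⇐ bis-MOM ether 9 (acid deprotection) ⇐ aryl bromide 8 (Stille prenylation; the prenyl C–C bond is made last, so the alkene never meets an oxidant).
2. Ring C of isoflavone 8 ⇐ keto acetal 7 (O1–C2 bond; base-induced ring closure with loss of two MeOH).
3. Keto acetal 7 ⇐ chalcone 6 by the new iodoarene-catalysed oxidative 1,2-aryl shift (C3–C1' bond).
4. Chalcone 6 ⇐ ring A ketone 2 + ring B aldehyde 5 (Claisen–Schmidt); 2 comes from 1 and 5 from 3 by selective O-alkylations.
5. Ring order: rings A and B are bought intact; ring C is the only ring formed (step 6).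

Assumption: the target has no stereocentre and its side-chain alkene carries two identical methyl groups, so it is achiral and "single enantiomer" calls for no stereocontrol; compounds 1 and 3 are taken as catalogue chemicals.

## Route

Step 1
Reactants: 1 ring A ketone 1-(2,4-dihydroxy-6-methoxyphenyl)ethan-1-one
Product: 2 ring A MOM ether 1-[2-hydroxy-6-methoxy-4-(methoxymethoxy)phenyl]ethan-1-one
Conditions: MOMCl (1.1 equiv), K2CO3 (1.5 equiv), acetone, 0 °C to rt
Reagents that add atoms: chloromethyl methyl ether (MOMCl), COCCl
Why: The 2-hydroxyl is locked in a hydrogen bond to the ketone, so Williamson-type O-alkylation takes place only at the more acidic, exposed 4-hydroxyl.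

Step 2
Reactants: 3 catechol aldehyde 3-bromo-4,5-dihydroxybenzaldehyde
Product: 4 phenol aldehyde 3-bromo-5-hydroxy-4-methoxybenzaldehyde
Conditions: MeI (1.1 equiv), Li2CO3 (1.2 equiv), DMF, 40 °C
Reagents that add atoms: iodomethane (MeI), CI
Why: The 4-hydroxyl (para to the aldehyde, ortho to bromine) is markedly more acidic than the 5-hydroxyl, so the weak base forms only that phenoxide and SN2 methylation (Williamson ether synthesis) gives the 4-methyl ether.

Step 3
Reactants: 4 phenol aldehyde 3-bromo-5-hydroxy-4-methoxybenzaldehyde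
Product: 5 ring B aldehyde 3-bromo-4-methoxy-5-(methoxymethoxy)benzaldehyde
Conditions: MOMCl (1.3 equiv), K2CO3 (2 equiv), acetone, rt
Reagents that add atoms: chloromethyl methyl ether (MOMCl), COCCl
Why: Williamson-type MOM protection of the one remaining phenol masks it for the strongly basic condensation and the later oxidation.

Step 4
Reactants: 2 ring A MOM ether 1-[2-hydroxy-6-methoxy-4-(methoxymethoxy)phenyl]ethan-1-one; 5 ring B aldehyde 3-bromo-4-methoxy-5-(methoxymethoxy)benzaldehyde
Product: 6 chalcone (E)-3-[3-bromo-4-methoxy-5-(methoxymethoxy)phenyl]-1-[2-hydroxy-6-methoxy-4-(methoxymethoxy)phenyl]prop-2-en-1-one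
Conditions: KOH (50% aq, excess), EtOH, rt, 48 h; then cold AcOH to pH 6
Reagents that add atoms: none
Why: Claisen–Schmidt condensation (aldol addition of the methyl ketone enolate to the non-enolisable aldehyde, then E1cB dehydration) gives the thermodynamically favoured E-enone, and the MOM ethers and aryl bromide are inert to hydroxide.

Step 5
Reactants: 6 chalcone (E)-3-[3-bromo-4-methoxy-5-(methoxymethoxy)phenyl]-1-[2-hydroxy-6-methoxy-4-(methoxymethoxy)phenyl]prop-2-en-1-one
Product: 7 keto acetal rac-2-[3-bromo-4-methoxy-5-(methoxymethoxy)phenyl]-1-[2-hydroxy-6-methoxy-4-(methoxymethoxy)phenyl]-3,3-dimethoxypropan-1-one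
Conditions: 4-iodotoluene (20 mol%), mCPBA (1.3 equiv, added over 2 h), TsOH·H2O (10 mol%), MeOH, 0 °C to rt
Reagents that add atoms: methanol, CO
Why: Proposed new method: an iodoarene-catalysed oxidative 1,2-aryl shift (migratory geminal dimethoxylation) of a free 2'-hydroxychalcone, in which mCPBA oxidises 4-iodotoluene (monovalent iodine) to an aryl-λ3-iodane (trivalent iodine) that, with acid activation and methanol, adds across the enone (MeO to the benzylic β-carbon, iodane to the α-carbon); the 4-methoxy-bearing ring B then migrates from Cβ to Cα through a phenonium ion as the hypernucleofugal iodoarene leaves and closes the catalytic cycle, and methanol traps the oxocarbenium ion as the dimethyl acetal, which forges the C3–C1' bond of the isoflavone (the new stereocentre is racemic and is erased in step 6); the closest known reaction types are the same chalcone rearrangement run with stoichiometric thallium trinitrate or stoichiometric aryl-λ3-iodanes, and the iodoarene/mCPBA-catalysed α-oxygenation of ketones and migratory geminal difluorination of cinnamic acid derivatives.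

Step 6
Reactants: 7 keto acetal rac-2-[3-bromo-4-methoxy-5-(methoxymethoxy)phenyl]-1-[2-hydroxy-6-methoxy-4-(methoxymethoxy)phenyl]-3,3-dimethoxypropan-1-one
Product: 8 bromo isoflavone 3-[3-bromo-4-methoxy-5-(methoxymethoxy)phenyl]-5-methoxy-7-(methoxymethoxy)-4H-chromen-4-one
Conditions: NaOMe (3 equiv), MeOH, 65 °C
Reagents that add atoms: none
Why: A methoxide-mediated elimination, oxa-Michael addition and elimination cascade (the base variant of the classical acetal-to-isoflavone ring closure) lets the 2-phenoxide displace both methoxy groups as methanol and close ring C without acid, so the MOM ethers survive.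

Step 7
Reactants: 8 bromo isoflavone 3-[3-bromo-4-methoxy-5-(methoxymethoxy)phenyl]-5-methoxy-7-(methoxymethoxy)-4H-chromen-4-one
Product: 9 prenyl isoflavone 5-methoxy-3-[4-methoxy-3-(methoxymethoxy)-5-(3-methylbut-2-en-1-yl)phenyl]-7-(methoxymethoxy)-4H-chromen-4-one
Conditions: tributyl(3-methylbut-2-en-1-yl)stannane (1.5 equiv), Pd(PPh3)4 (5 mol%), DMF, 100 °C
Reagents that add atoms: tributyl(3-methylbut-2-en-1-yl)stannane, CCCC[Sn](CCCC)(CCCC)CC=C(C)C
Why: Stille cross-coupling (oxidative addition of zerovalent palladium into the aryl C–Br bond, transfer of the prenyl group from tin through its α-carbon, reductive elimination) gives the linear prenyl arene under neutral conditions that the chromone and MOM ethers tolerate.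

Step 8
Reactants: 9 prenyl isoflavone 5-methoxy-3-[4-methoxy-3-(methoxymethoxy)-5-(3-methylbut-2-en-1-yl)phenyl]-7-(methoxymethoxy)-4H-chromen-4-one
Product: 10 target 7-hydroxy-3-[3-hydroxy-4-methoxy-5-(3-methylbut-2-en-1-yl)phenyl]-5-methoxy-4H-chromen-4-one
Conditions: HCl (1.25 M in MeOH), 45 °C
Reagents that add atoms: none
Why: Acid-catalysed acetal exchange with methanol removes both MOM ethers, while the prenyl group (no ortho-hydroxyl to cyclise onto), the two aryl methyl ethers and the chromone survive the mild acid.

## Compound list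

1 | ring A ketone 1-(2,4-dihydroxy-6-methoxyphenyl)ethan-1-one | CC(=O)c1c(O)cc(O)cc1OC | starting material
2 | ring A MOM ether 1-[2-hydroxy-6-methoxy-4-(methoxymethoxy)phenyl]ethan-1-one | CC(=O)c1c(O)cc(OCOC)cc1OC | intermediate
3 | catechol aldehyde 3-bromo-4,5-dihydroxybenzaldehyde | O=Cc1cc(O)c(O)c(Br)c1 | starting material
4 | phenol aldehyde 3-bromo-5-hydroxy-4-methoxybenzaldehyde | O=Cc1cc(O)c(OC)c(Br)c1 | intermediate
5 | ring B aldehyde 3-bromo-4-methoxy-5-(methoxymethoxy)benzaldehyde | O=Cc1cc(OCOC)c(OC)c(Br)c1 | intermediate
6 | chalcone (E)-3-[3-bromo-4-methoxy-5-(methoxymethoxy)phenyl]-1-[2-hydroxy-6-methoxy-4-(methoxymethoxy)phenyl]prop-2-en-1-one | COCOc1cc(O)c(C(=O)/C=C/c2cc(Br)c(OC)c(OCOC)c2)c(OC)c1 | intermediate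
7 | keto acetal rac-2-[3-bromo-4-methoxy-5-(methoxymethoxy)phenyl]-1-[2-hydroxy-6-methoxy-4-(methoxymethoxy)phenyl]-3,3-dimethoxypropan-1-one (racemate) | COCOc1cc(O)c(C(=O)C(C(OC)OC)c2cc(Br)c(OC)c(OCOC)c2)c(OC)c1 | intermediate
8 | bromo isoflavone 3-[3-bromo-4-methoxy-5-(methoxymethoxy)phenyl]-5-methoxy-7-(methoxymethoxy)-4H-chromen-4-one | COCOc1cc(OC)c2c(c1)occ(-c3cc(Br)c(OC)c(OCOC)c3)c2=O | intermediate
9 | prenyl isoflavone 5-methoxy-3-[4-methoxy-3-(methoxymethoxy)-5-(3-methylbut-2-en-1-yl)phenyl]-7-(methoxymethoxy)-4H-chromen-4-one | COCOc1cc(OC)c2c(c1)occ(-c3cc(CC=C(C)C)c(OC)c(OCOC)c3)c2=O | intermediate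
10 | target 7-hydroxy-3-[3-hydroxy-4-methoxy-5-(3-methylbut-2-en-1-yl)phenyl]-5-methoxy-4H-chromen-4-one (achiral) | COc1c(O)cc(-c2coc3cc(O)cc(OC)c3c2=O)cc1CC=C(C)C | target

## Step count and risks

Total step count: 8.
Longest linear sequence: 7 steps (3 → 4 → 5 → 6 → 7 → 8 → 9 → 10); ring A enters after one step.

Three steps most likely to fail:

**Step 5 (the proposed new step).** The risks are slow catalyst turnover, attack of the iodane on the electron-rich ring A, and partial loss of MOM under the acid co-catalyst. The fallback sets out from chalcone 6 and abandons iodine redox catalysis and the peracid for the classical stoichiometric oxythallation route: thallium trinitrate trihydrate, Tl(NO3)3·3H2O (1.1 equiv), in MeOH/CH(OMe)3 at rt. Trivalent thallium adds to the enone with methanol and the aryl group shifts as monovalent thallium leaves. This is established chemistry for 2'-hydroxy-4',6'-dialkoxychalcones; it gives keto acetal 7 itself, where it comes back to the route, and makes no new compound (F0).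

**Step 6.** The risk is a sluggish base-induced elimination on the phenoxide, or opening of the pyranone by methoxide. The fallback sets out from keto acetal 7 and uses the standard acid ring closure (HCl, 1.25 M in MeOH, 65 °C). This closes ring C reliably but also removes both MOM groups, giving the diphenol 3-(3-bromo-5-hydroxy-4-methoxyphenyl)-7-hydroxy-5-methoxy-4H-chromen-4-one F1. Re-protection of both phenols (MOMCl, K2CO3, acetone, rt) comes back to the route at bromo isoflavone 8.

**Step 7.** The risk is transfer of the prenyl group through its γ-carbon (reverse-prenyl isomer) or slow coupling next to the methoxy group. The fallback sets out from bromo isoflavone 8 and builds the prenyl group in two stages. Suzuki–Miyaura allylation (allylboronic acid pinacol ester, Pd(dppf)Cl2, CsF, THF, 70 °C), where both ends of the allyl unit give the same product, leads to the allyl isoflavone 5-methoxy-3-[4-methoxy-3-(methoxymethoxy)-5-(prop-2-en-1-yl)phenyl]-7-(methoxymethoxy)-4H-chromen-4-one F2. Olefin cross-metathesis with excess 2-methylbut-2-ene (second-generation Grubbs catalyst, 5 mol%, CH2Cl2, 40 °C) then turns the allyl into the prenyl group and comes back to the route at prenyl isoflavone 9.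

## Further compounds

F0 | step 5 | none | none
F1 | step 6 | 3-(3-bromo-5-hydroxy-4-methoxyphenyl)-7-hydroxy-5-methoxy-4H-chromen-4-one | COc1cc(O)cc2occ(-c3cc(O)c(OC)c(Br)c3)c(=O)c12
F2 | step 7 | 5-methoxy-3-[4-methoxy-3-(methoxymethoxy)-5-(prop-2-en-1-yl)phenyl]-7-(methoxymethoxy)-4H-chromen-4-one | COCOc1cc(OC)c2c(c1)occ(-c3cc(CC=C)c(OC)c(OCOC)c3)c2=O
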